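## Retrosynthetic overview

1. Target ⇐ acid-catalysed MeOH exchange at the peroxyketal carbon (anomeric control of C6) ⇐ (3S)-peroxyhemiketal ⇐ enantioselective O2-insertion ring expansion (4 → 6) of a 1,2-disubstituted cyclobutanol. This key step makes the 1,2-dioxane, the O–O bond and the C3 stereocentre.
2. Cyclobutanol ⇐ C16 dienynyl Grignard + methyl 2-(2-oxocyclobutyl)acetate (from cyclobutanone by hydrazone alkylation).
3. C16 chloro-dienyne ⇐ B-alkyl Suzuki coupling of nona-1,8-diene/9-BBN with an (E)-chloroenyne (5-chloropent-1-yne + (E)-1,2-dichloroethene); the diene ⇐ allylmagnesium bromide + 6-bromohex-1-ene.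
4. Ring order: the cyclobutane is bought; the only ring made is the 1,2-dioxane, formed last by ring expansion.

Assumption: the sense of induction of the new cobalt catalyst cannot be predicted; the ligand enantiomer is chosen so that the (3S)-peroxide is formed.

Dioxane numbering used throughout: O1–O2, C3 = CH(CH2CO2Me), C6 = peroxyketal carbon. The target is (3S,6R), with OMe cis to CH2CO2Me.

## Route

Step 1
Reactants: 1 cyclobutanone; 2 N,N-dimethylhydrazine
Product: 3 cyclobutanone N,N-dimethylhydrazone
Conditions: Me2NNH2 (1.5 equiv), AcOH (cat.), EtOH, 70 °C; distil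
Reagents that add atoms: none
Why: Hydrazone condensation masks the strained ketone so that it can be mono-alkylated without self-aldol; no stereocentre is formed.

Step 2
Reactants: 3 cyclobutanone N,N-dimethylhydrazone; 4 methyl bromoacetate
Product: 7 methyl 2-(2-oxocyclobutyl)acetate, via lithium azaenolate 5 (not isolated), via alkylated hydrazone 6 (not isolated)
Conditions: LDA, THF, 0 °C; 4, −78 °C → rt; then 1 M aq. oxalic acid, Et2O, rt
Reagents that add atoms: water O
Why: Azaenolate (hydrazone) alkylation by SN2 on the α-bromo ester, then mild hydrolysis back to the ketone; the α-stereocentre is left racemic because it is erased in step 7.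

Step 3
Reactants: 8 6-bromohex-1-ene; 9 allylmagnesium bromide
Product: 10 nona-1,8-diene
Conditions: Li2CuCl4 (2 mol%), THF, 0 °C → rt; distil
Reagents that add atoms: none
Why: Copper-catalysed sp3–sp3 Grignard coupling (Kochi type) of an allyl Grignard with a primary bromide; no stereocentre.

Step 4
Reactants: 11 5-chloropent-1-yne; 12 (E)-1,2-dichloroethene
Product: 13 (E)-1,7-dichlorohept-1-en-3-yne
Conditions: 12 (5 equiv), Pd(PPh3)4 (5 mol%), CuI (10 mol%), n-BuNH2 (2 equiv), Et2O, rt
Reagents that add atoms: none
Why: Sonogashira coupling; the excess dihalide gives clean mono-coupling with retention of the E geometry, and the alkyl chloride is inert.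

Step 5
Reactants: 10 nona-1,8-diene; 13 (E)-1,7-dichlorohept-1-en-3-yne
Product: 15 (10E)-16-chlorohexadeca-1,10-dien-12-yne, via B-(non-8-enyl)-9-BBN 14 (not isolated)
Conditions: 10 (3 equiv), 9-BBN (1.1 equiv), THF, 0 °C → rt; then 13 (1.0 equiv), Pd(OAc)2 (3 mol%), SPhos (6 mol%), 3 M aq. K3PO4, THF, 40 °C
Reagents that add atoms: none
Why: Anti-Markovnikov hydroboration (excess diene keeps it to one end) and B-alkyl Suzuki–Miyaura coupling at the alkyne-activated alkenyl chloride with retention of the E geometry; the primary alkyl chloride does not react.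

Step 6
Reactants: 15 (10E)-16-chlorohexadeca-1,10-dien-12-yne; 7 methyl 2-(2-oxocyclobutyl)acetate
Product: 17 methyl 2-{2-[(6E)-hexadeca-6,15-dien-4-yn-1-yl]-2-hydroxycyclobutyl}acetate, via dienynylmagnesium chloride 16 (not isolated)
Conditions: Mg (I2-activated), THF, 60 °C; then LaCl3·2LiCl (1 equiv), 7, THF, −78 °C; pH 7 buffer at −78 °C
Reagents that add atoms: none
Why: Grignard formation and lanthanide-promoted 1,2-addition to the strained ketone, far faster than ester attack or enolisation at −78 °C. Attack anti to the acetate arm gives mainly the cis-hydroxy ester, and the racemic diastereomer mixture is used as such because both stereocentres are destroyed in step 7; the cold neutral quench avoids lactonisation.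

Step 7
Reactants: 17 methyl 2-{2-[(6E)-hexadeca-6,15-dien-4-yn-1-yl]-2-hydroxycyclobutyl}acetate
Product: 19 methyl 2-{(3S,6R)-6-[(6E)-hexadeca-6,15-dien-4-yn-1-yl]-6-methoxy-1,2-dioxan-3-yl}acetate, via peroxyhemiketal 18 (not isolated)
Conditions: [Co(pdp)](OTf)2 (10 mol%, with the ligand enantiomer that gives (3S)-18; pdp = N,N'-bis(2-pyridylmethyl)-2,2'-bipyrrolidine), 5% O2 in N2 (1 atm), CH2Cl2, −20 °C; then MeOH, CSA (20 mol%), 0 °C → rt
Reagents that add atoms: dioxygen O=O; methanol CO
Why: Proposed new method: a chiral cis-α cobalt(II) aminopyridine complex replaces Co(acac)2 in the aerobic oxygenative ring expansion of a cyclobutanol. The Co(III) cyclobutanolate undergoes strain-driven β-scission of the more substituted C1–C2 bond; the secondary γ-keto radical, still held at the metal through the new ketone, should collapse inside the chiral pocket onto the cis Co(III)–superoxo ligand faster than it meets free O2 (kept dilute by 5% O2 and −20 °C), which sets C3 as S; the Co–alkylperoxide then closes on the ketone to the six-membered peroxyhemiketal. The closest known chemistry is the racemic Co(acac)2/O2 ring expansion of cyclobutanols to 1,2-dioxan-3-ols, together with cage-controlled radical rebound in chiral Mn/Fe aminopyridine oxidations; enantioselective capture of an unstabilised alkyl radical by O2 has no small-molecule precedent. The acid-catalysed exchange with MeOH via the peroxycarbenium ion is thermodynamic: OMe axial (anomeric effect) and both carbon chains equatorial, which is the 6R (cis) isomer.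

## Compound list

1 | cyclobutanone | O=C1CCC1 | starting material
2 | N,N-dimethylhydrazine | CN(C)N | starting material
3 | cyclobutanone N,N-dimethylhydrazone (1-cyclobutylidene-2,2-dimethylhydrazine) | CN(C)N=C1CCC1 | intermediate
4 | methyl bromoacetate | COC(=O)CBr | starting material
5 | lithium azaenolate of 3 (lithium 1-(cyclobut-1-en-1-yl)-2,2-dimethylhydrazin-1-ide) | [Li]N(N(C)C)C1=CCC1 | intermediate
6 | methyl 2-[2-(dimethylhydrazinylidene)cyclobutyl]acetate (racemic, C=N isomers) | COC(=O)CC1CCC1=NN(C)C | intermediate
7 | methyl 2-(2-oxocyclobutyl)acetate (racemic) | COC(=O)CC1CCC1=O | intermediate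
8 | 6-bromohex-1-ene | C=CCCCCBr | starting material
9 | allylmagnesium bromide | C=CC[Mg]Br | starting material
10 | nona-1,8-diene | C=CCCCCCC=C | intermediate
11 | 5-chloropent-1-yne | C#CCCCCl | starting material
12 | (E)-1,2-dichloroethene | Cl/C=C/Cl | starting material
13 | (E)-1,7-dichlorohept-1-en-3-yne | Cl/C=C/C#CCCCCl | intermediate
14 | 9-(non-8-en-1-yl)-9-borabicyclo[3.3.1]nonane | C=CCCCCCCCB1C2CCCC1CCC2 | intermediate
15 | (10E)-16-chlorohexadeca-1,10-dien-12-yne | C=CCCCCCCC/C=C/C#CCCCCl | intermediate
16 | [(6E)-hexadeca-6,15-dien-4-yn-1-yl]magnesium chloride | C=CCCCCCCC/C=C/C#CCCC[Mg]Cl | intermediate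
17 | methyl 2-{2-[(6E)-hexadeca-6,15-dien-4-yn-1-yl]-2-hydroxycyclobutyl}acetate (racemic, both ring diastereomers, major with OH cis to CH2CO2Me; ring configuration not specified because all isomers converge) | C=CCCCCCCC/C=C/C#CCCCC1(O)CCC1CC(=O)OC | intermediate
18 | methyl 2-{(3S)-6-[(6E)-hexadeca-6,15-dien-4-yn-1-yl]-6-hydroxy-1,2-dioxan-3-yl}acetate (C6 hemiketal epimers in equilibrium) | C=CCCCCCCC/C=C/C#CCCCC1(O)CC[C@@H](CC(=O)OC)OO1 | intermediate
19 | methyl 2-{(3S,6R)-6-[(6E)-hexadeca-6,15-dien-4-yn-1-yl]-6-methoxy-1,2-dioxan-3-yl}acetate | C=CCCCCCCC/C=C/C#CCCC[C@]1(OC)CC[C@@H](CC(=O)OC)OO1 | target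

## Step count and risk

Total steps: 7. Longest linear sequence: 4 steps (3 → 5 → 6 → 7; the branches 4 → 5 → 6 → 7 and 1 → 2 → 6 → 7 are equally long).

Three steps most likely to fail:

**Step 7 (the new enantioselective ring expansion).** The risk is low ee, because free O2 may capture the radical outside the catalyst pocket, or an inactive catalyst. The fallback uses known chemistry, sets out from 17 and comes back at 19. Cyclobutanol 17 is ring-expanded with achiral Co(acac)2 (20 mol%) under O2 (1 atm) at 40 °C, the established racemic cyclobutanol-to-1,2-dioxan-3-ol oxygenation. This gives 18 as a 1:1 mixture with its mirror image, (3R)-peroxyhemiketal F1. MeOH/CSA converts the pair into the racemic methoxy peroxyketal, that is 19 and its enantiomer F2. The enantiomers are separated by preparative HPLC on an amylose-carbamate chiral phase to give 19.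

**Step 6 (Grignard formation from the polyunsaturated chloride and addition to the keto ester).** The risks are sluggish or impure Grignard formation, enolisation, and lactonisation of the cis-hydroxy ester. The fallback moves the side-chain assembly to the end, sets out from 7 and 14, and comes back at 19. Keto ester 7 is treated at −78 °C with [5-(trimethylsilyl)pent-4-yn-1-yl]magnesium chloride F3, made from commercial (5-chloropent-1-yn-1-yl)trimethylsilane and Mg, to give methyl 2-{2-hydroxy-2-[5-(trimethylsilyl)pent-4-yn-1-yl]cyclobutyl}acetate F4. Ring expansion and MeOH exchange under the conditions of step 7 (or of its fallback) lead through the silylated peroxyhemiketal F5 (not isolated) to the silylated methoxy dioxane F6. Buffered TBAF/AcOH in THF at 0 °C gives the terminal alkyne, methyl 2-[(3S,6R)-6-methoxy-6-(pent-4-yn-1-yl)-1,2-dioxan-3-yl]acetate F7. Separately, borane 14 is coupled at the C–I bond of (E)-1-chloro-2-iodoethene (Pd(PPh3)4, aq. K3PO4, THF, rt) to give (E)-1-chloroundeca-1,10-diene F8. Sonogashira coupling of F7 with F8 (PdCl2(PhCN)2, CuI, piperidine, rt, short reaction time) gives 19; palladium couplings on alkyne-bearing 1,2-dioxanes are known to leave the peroxide intact.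

**Step 5 (mono-hydroboration of the diene and B-alkyl Suzuki coupling at an alkenyl chloride).** The risks are bis-hydroboration and slow oxidative addition. The fallback replaces the borane by a Grignard reagent and the palladium step by an iron-catalysed Kumada-type coupling; it sets out from 9 and 13 and comes back at 15. Allylmagnesium bromide 9 displaces the bromide of commercial 1-bromo-6-chlorohexane (Li2CuCl4 cat., THF, 0 °C) to give 9-chloronon-1-ene F9. Mg in THF converts it into non-8-en-1-ylmagnesium chloride F10, which couples with the alkenyl chloride of 13 under Fe(acac)3 (5 mol%) in THF/NMP at 0 °C with retention of geometry, to give 15.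

## Further compounds

F1 | step 7 | methyl 2-{(3R)-6-[(6E)-hexadeca-6,15-dien-4-yn-1-yl]-6-hydroxy-1,2-dioxan-3-yl}acetate | C=CCCCCCCC/C=C/C#CCCCC1(O)CC[C@H](CC(=O)OC)OO1
F2 | step 7 | methyl 2-{(3R,6S)-6-[(6E)-hexadeca-6,15-dien-4-yn-1-yl]-6-methoxy-1,2-dioxan-3-yl}acetate | C=CCCCCCCC/C=C/C#CCCC[C@@]1(OC)CC[C@H](CC(=O)OC)OO1
F3 | step 6 | [5-(trimethylsilyl)pent-4-yn-1-yl]magnesium chloride | C[Si](C)(C)C#CCCC[Mg]Cl
F4 | step 6 | methyl 2-{2-hydroxy-2-[5-(trimethylsilyl)pent-4-yn-1-yl]cyclobutyl}acetate (racemic, both diastereomers) | COC(=O)CC1CCC1(O)CCCC#C[Si](C)(C)C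
F5 | step 6 | methyl 2-{(3S)-6-hydroxy-6-[5-(trimethylsilyl)pent-4-yn-1-yl]-1,2-dioxan-3-yl}acetate | C[Si](C)(C)C#CCCCC1(O)CC[C@@H](CC(=O)OC)OO1
F6 | step 6 | methyl 2-{(3S,6R)-6-methoxy-6-[5-(trimethylsilyl)pent-4-yn-1-yl]-1,2-dioxan-3-yl}acetate | C[Si](C)(C)C#CCCC[C@]1(OC)CC[C@@H](CC(=O)OC)OO1
F7 | step 6 | methyl 2-[(3S,6R)-6-methoxy-6-(pent-4-yn-1-yl)-1,2-dioxan-3-yl]acetate | C#CCCC[C@]1(OC)CC[C@@H](CC(=O)OC)OO1
F8 | step 6 | (E)-1-chloroundeca-1,10-diene | C=CCCCCCCC/C=C/Cl
F9 | step 5 | 9-chloronon-1-ene | C=CCCCCCCCCl
F10 | step 5 | non-8-en-1-ylmagnesium chloride | C=CCCCCCCC[Mg]Cl
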